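The five-membered ring is cut at C1–C2 and at the ring-fusion bond C3a–C8a (azulene numbering). This leaves C2–C3–C3a, whose central carbon carries the tertiary oxygen, as a 2-oxyallyl unit, and C8a–C1, the methyl-bearing quaternary carbon and its CH2, as an enamine C=C. The key step is a reductive oxyallyl–enamine [3+2] cycloaddition (Noyori cyclopentenone synthesis) of tetrabromoacetone with the morpholine enamine of 2-methylpent-4-enal. It should form both bonds and the quaternary centre in one operation and give 4-allyl-4-methylcyclopentenone. Aldol addition, kinetic resolution, ring-closing metathesis to the seven-membered ring, isopropyl addition, alkene reduction and vanilloylation complete the synthesis.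

Key step: step 2

Remark: nothing in the enamine differentiates its two faces, so the quaternary centre is expected as a racemate; the absolute configuration is introduced by kinetic resolution of alcohol 9 (step 5).

Step 1
Reactants: 1 2-methylpent-4-enal (racemate); 2 morpholine
Product: 3 4-(2-methylpenta-1,4-dien-1-yl)morpholine (E/Z mixture)
Conditions: p-TsOH (cat.), cyclohexane, reflux, Dean–Stark
Reagents that add atoms: none
Why: Acid-catalysed condensation with azeotropic removal of water should give the trisubstituted enamine (Stork enamine formation); the E/Z ratio and the original stereocentre do not matter because this carbon becomes the quaternary centre in step 2.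

Step 2
Reactants: 3 4-(2-methylpenta-1,4-dien-1-yl)morpholine; 4 1,1,3,3-tetrabromopropan-2-one
Product: 6 (±)-4-methyl-4-(prop-2-en-1-yl)cyclopent-2-en-1-one, via dibromo morpholino cyclopentanone cycloadduct 5 (not isolated)
Conditions: Fe2(CO)9, benzene, 40 °C; then Zn–Cu couple, NH4Cl, MeOH, 25 °C
Reagents that add atoms: none
Why: Fe2(CO)9 should reduce 4 by two electrons to a 1,3-dibromo-2-oxyallyl cation held on divalent iron; the nucleophilic β-carbon of enamine 3 adds to one terminus (bond C3a–C8a of the target) and the resulting iron enolate closes on the iminium carbon (bond C1–C2), a stepwise [3+2] cycloaddition. Zn–Cu then removes both bromines, the zinc enolate expelling morpholine to leave the enone. The closest known reaction type is the Noyori iron-carbonyl cyclopentenone synthesis from α,α′-dibromo ketones and enamines, used here in its tetrabromoacetone/Zn–Cu form for an unsubstituted oxyallyl unit. The cyclopentane ring closes by 5-exo-trig Mannich-type attack of the enolate carbon on C=N+. The quaternary carbon is the only stereocentre that survives and should form as a racemate, since no element controls its faces. The step needs attack on the enamine C=C and not on the isolated vinyl group, which the much higher nucleophilicity of the enamine should secure; the symmetric oxyallyl removes any regiochemical question.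

Step 3
Reactants: 7 3-methylbut-3-en-1-ol
Product: 8 3-methylbut-3-enal
Conditions: Dess–Martin periodinane, pyridine, CH2Cl2, 0 °C
Reagents that add atoms: none
Why: Buffered Dess–Martin oxidation should give the β,γ-unsaturated aldehyde without migration of the double bond into conjugation; 8 is used at once as a solution.

Step 4
Reactants: 6 (±)-4-methyl-4-(prop-2-en-1-yl)cyclopent-2-en-1-one; 8 3-methylbut-3-enal
Product: 9 rac-(4S,5S)-5-[(1S)-1-hydroxy-3-methylbut-3-en-1-yl]-4-methyl-4-(prop-2-en-1-yl)cyclopent-2-en-1-one
Conditions: LiN(i-Pr)2, THF, −78 °C; then 8; AcOH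
Reagents that add atoms: none
Why: The base removes the only enolisable (α′) proton, and the ring-locked E-enolate should add through a Zimmerman–Traxler chair (lithium aldol, anti) with the aldehyde approaching anti to the allyl group on the neighbouring quaternary carbon, which sets both new stereocentres relative to it; minor diastereomers are removed by chromatography.

Step 5
Reactants: 9 racemic aldol
Product: 10 (4S,5S)-5-[(1S)-1-hydroxy-3-methylbut-3-en-1-yl]-4-methyl-4-(prop-2-en-1-yl)cyclopent-2-en-1-one (single enantiomer)
Conditions: Burkholderia cepacia lipase (Amano PS), vinyl acetate, t-BuOMe, 30 °C, stopped just past half conversion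
Reagents that add atoms: none
Why: Lipase-catalysed kinetic resolution by transesterification; by the Kazlauskas rule the (1R)-carbinol enantiomer should be acetylated and the (1S)-alcohol 10 recovered, which fixes the absolute configuration of all three stereocentres.

Step 6
Reactants: 10 resolved aldol
Product: 11 (3aS,4S,8aS)-4-hydroxy-6,8a-dimethyl-4,5,8,8a-tetrahydroazulen-3(3aH)-one (trans-fused; locants as in the target ester)
Conditions: second-generation Grubbs catalyst (5 mol%), CH2Cl2 (0.005 M), 40 °C
Reagents that add atoms: none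
Why: Ring-closing metathesis of the allyl and 2-methylallyl groups, which are trans on the cyclopentenone, should close the seven-membered ring with its trisubstituted C6=C7 alkene and the trans ring fusion; the electron-poor enone C=C does not take part.

Step 7
Reactants: 11 bicyclic hydroxy enone
Product: 12 (3S,3aS,4S,8aS)-6,8a-dimethyl-3-(propan-2-yl)-3,3a,4,5,8,8a-hexahydroazulene-3,4-diol
Conditions: i-PrMgCl, CeCl3, THF, −78 to 0 °C
Reagents that add atoms: isopropylmagnesium chloride, CC(C)[Mg]Cl
Why: Organocerium 1,2-addition to the enone carbonyl should suppress enolisation, hydride transfer and conjugate addition; the angular methyl and the C3a–C4 bond shield the β face, so attack from the α face places the new hydroxyl cis to the angular methyl.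

Step 8
Reactants: 12 allylic tertiary alcohol
Product: 13 (3R,3aS,4S,8aR)-6,8a-dimethyl-3-(propan-2-yl)-1,2,3,3a,4,5,8,8a-octahydroazulene-3,4-diol (jaeschkeanadiol)
Conditions: 2-nitrobenzenesulfonyl hydrazide, Et3N, CH2Cl2, 25 °C
Reagents that add atoms: none
Why: Diimide generated in the flask should reduce the cis-disubstituted cyclopentene much faster than the trisubstituted cycloheptene (chemoselective diimide reduction), so the ring alkene of the target is kept and no stereocentre is touched.

Step 9
Reactants: 13 jaeschkeanadiol; 14 4-(acetyloxy)-3-methoxybenzoic acid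
Product: 15 (3R,3aS,4S,8aR)-3-hydroxy-6,8a-dimethyl-3-(propan-2-yl)-1,2,3,3a,4,5,8,8a-octahydroazulen-4-yl 4-(acetyloxy)-3-methoxybenzoate
Conditions: DCC, DMAP (cat.), CH2Cl2, 25 °C
Reagents that add atoms: none
Why: Steglich esterification should acylate only the secondary hydroxyl, with retention at C4; the tertiary carbinol is inert under these conditions.

Step 10
Reactants: 15 O-acetyl teferin
Product: 16 teferin, (3R,3aS,4S,8aR)-3-hydroxy-6,8a-dimethyl-3-(propan-2-yl)-1,2,3,3a,4,5,8,8a-octahydroazulen-4-yl 4-hydroxy-3-methoxybenzoate
Conditions: pyrrolidine, CH2Cl2, 0 °C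
Reagents that add atoms: none
Why: Aminolysis of the phenyl acetate, an activated ester, should be far faster than attack on the hindered alkyl benzoate, so the phenol is freed without loss of the vanillate.

Compound list
1 | 2-methylpent-4-enal (racemate) | C=CCC(C)C=O | starting material
2 | morpholine | C1COCCN1 | starting material
3 | 4-(2-methylpenta-1,4-dien-1-yl)morpholine (E/Z mixture) | C=CCC(C)=CN1CCOCC1 | intermediate
4 | 1,1,3,3-tetrabromopropan-2-one | O=C(C(Br)Br)C(Br)Br | starting material
5 | 2,5-dibromo-3-methyl-4-(morpholin-4-yl)-3-(prop-2-en-1-yl)cyclopentan-1-one (diastereomer mixture, not isolated) | O=C1C(Br)C(N2CCOCC2)C(C)(CC=C)C1Br | intermediate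
6 | (±)-4-methyl-4-(prop-2-en-1-yl)cyclopent-2-en-1-one | O=C1C=CC(C)(CC=C)C1 | intermediate
7 | 3-methylbut-3-en-1-ol | C=C(C)CCO | starting material
8 | 3-methylbut-3-enal | C=C(C)CC=O | intermediate
9 | rac-(4S,5S)-5-[(1S)-1-hydroxy-3-methylbut-3-en-1-yl]-4-methyl-4-(prop-2-en-1-yl)cyclopent-2-en-1-one (both enantiomers) | C=C(C)C[C@H](O)[C@H]1C(=O)C=C[C@]1(C)CC=C.C=C(C)C[C@@H](O)[C@@H]1C(=O)C=C[C@@]1(C)CC=C | intermediate
10 | (4S,5S)-5-[(1S)-1-hydroxy-3-methylbut-3-en-1-yl]-4-methyl-4-(prop-2-en-1-yl)cyclopent-2-en-1-one | C=C(C)C[C@H](O)[C@H]1C(=O)C=C[C@]1(C)CC=C | intermediate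
11 | (3aS,4S,8aS)-4-hydroxy-6,8a-dimethyl-4,5,8,8a-tetrahydroazulen-3(3aH)-one | O[C@H]2CC(C)=CC[C@@]3(C)C=CC(=O)[C@H]23 | intermediate
12 | (3S,3aS,4S,8aS)-6,8a-dimethyl-3-(propan-2-yl)-3,3a,4,5,8,8a-hexahydroazulene-3,4-diol | O[C@H]2CC(C)=CC[C@@]3(C)C=C[C@@](O)(C(C)C)[C@H]23 | intermediate
13 | (3R,3aS,4S,8aR)-6,8a-dimethyl-3-(propan-2-yl)-1,2,3,3a,4,5,8,8a-octahydroazulene-3,4-diol (jaeschkeanadiol) | O[C@H]2CC(C)=CC[C@@]3(C)CC[C@@](O)(C(C)C)[C@H]23 | intermediate
14 | 4-(acetyloxy)-3-methoxybenzoic acid | CC(=O)Oc1ccc(C(=O)O)cc1OC | starting material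
15 | (3R,3aS,4S,8aR)-3-hydroxy-6,8a-dimethyl-3-(propan-2-yl)-1,2,3,3a,4,5,8,8a-octahydroazulen-4-yl 4-(acetyloxy)-3-methoxybenzoate | COc1cc(C(=O)O[C@H]2CC(C)=CC[C@@]3(C)CC[C@@](O)(C(C)C)[C@H]23)ccc1OC(C)=O | intermediate
16 | teferin | COc1cc(C(=O)O[C@H]2CC(C)=CC[C@@]3(C)CC[C@@](O)(C(C)C)[C@H]23)ccc1O | target

Total step count: 10. Longest linear sequence: 9 steps (1 → 3 → 6 → 9 → 10 → 11 → 12 → 13 → 15 → 16).

Steps most likely to fail

Step 2. The oxyallyl may be captured too slowly by the hindered enamine carbon that has to become quaternary, the terminal double bond may migrate under iron carbonyl, or the bromoketone may simply be reduced. The fallback sets out from 3 and comes back at 6: enamine 3 is C-alkylated with 2-methoxyallyl bromide (MeCN, reflux), the iminium salt and the enol ether are hydrolysed with aqueous acid to 2-methyl-4-oxo-2-(prop-2-en-1-yl)pentanal F1, and intramolecular aldol condensation (KOH, MeOH) closes the cyclopentenone 6.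

Step 5. The lipase may acylate the carbinol, which is flanked by two large groups, too slowly or with too little discrimination between the enantiomers. The fallback sets out from 9 and comes back at 10: racemic 9 is esterified with (2S)-methoxy(phenyl)acetic acid (DCC, DMAP). The diastereomeric esters (1S)-3-methyl-1-[(1S,5S)-5-methyl-2-oxo-5-(prop-2-en-1-yl)cyclopent-3-en-1-yl]but-3-en-1-yl (2S)-methoxy(phenyl)acetate F2 and (1R)-3-methyl-1-[(1R,5R)-5-methyl-2-oxo-5-(prop-2-en-1-yl)cyclopent-3-en-1-yl]but-3-en-1-yl (2S)-methoxy(phenyl)acetate F3 are separated by chromatography, and F2 is cleaved by mild methanolysis (K2CO3, MeOH, 0 °C) to 10.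

Step 7. The secondary organometallic may enolise the ketone or transfer hydride instead of adding, or the facial selectivity at the carbonyl may be poor. The fallback sets out from 11 and comes back at 13: isopropenylmagnesium bromide with CeCl3, a smaller sp2 nucleophile that cannot deliver hydride, is added to 11 to give (3S,3aS,4S,8aS)-6,8a-dimethyl-3-(prop-1-en-2-yl)-3,3a,4,5,8,8a-hexahydroazulene-3,4-diol F4. Diimide then saturates both the cyclopentene and the 1,1-disubstituted isopropenyl double bond in one operation, leaving the trisubstituted ring alkene, to give 13.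

Further compounds
F1 | step 2 | 2-methyl-4-oxo-2-(prop-2-en-1-yl)pentanal | C=CCC(C)(C=O)CC(C)=O
F2 | step 5 | (1S)-3-methyl-1-[(1S,5S)-5-methyl-2-oxo-5-(prop-2-en-1-yl)cyclopent-3-en-1-yl]but-3-en-1-yl (2S)-methoxy(phenyl)acetate | C=C(C)C[C@H](OC(=O)[C@@H](OC)c1ccccc1)[C@H]1C(=O)C=C[C@]1(C)CC=C
F3 | step 5 | (1R)-3-methyl-1-[(1R,5R)-5-methyl-2-oxo-5-(prop-2-en-1-yl)cyclopent-3-en-1-yl]but-3-en-1-yl (2S)-methoxy(phenyl)acetate | C=C(C)C[C@@H](OC(=O)[C@@H](OC)c1ccccc1)[C@@H]1C(=O)C=C[C@@]1(C)CC=C
F4 | step 7 | (3S,3aS,4S,8aS)-6,8a-dimethyl-3-(prop-1-en-2-yl)-3,3a,4,5,8,8a-hexahydroazulene-3,4-diol | O[C@H]2CC(C)=CC[C@@]3(C)C=C[C@@](O)(C(C)=C)[C@H]23
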